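The runs come from a simulation for substances that don't exist; the scatter is artificial.

- The target in this flask, which is the zeta run followed on, climbs ever more slowly, so I reckon with the gain still to come and not with the gain already made.

common to all: substrate 17 mM; initiator 9.5 mol%

|  | partner | transfer agent | remark | time |
|---|---|---|---|---|
| zeta | 1 equiv | 17 mM | the very flask that is asked about, followed so far |  |
| delta | 2 equiv | 17 mM | run made earlier |  |
| flask | 1.00 equiv | 17.0 mM |  | 40 min |

- zeta (time / min: target / %, substrate / %): 6.00: 33.4, 56.4; 12.0: 39.6, 46.8; 20.0: 41.7, 44.7; 25.0: 42.1, 43.7
- delta (time / min: target / %, substrate / %): 1.00: 16.5, 82.5; 2.00: 26.9, 70.7; 3.00: 34.1, 62.6; 4.00: 38.4, 55.9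

(standard deviation of a reading: 0.3 percentage points)

- south-east: at 40 min add substrate, 50.0% of the amount charged, then wait 12 min
- north-west: at 40 min take out 90% of the by-product then present, then wait 12 min
- west: at 40 min add partner, 100% of the amount charged, then wait 12 min
- south-west: change nothing and wait 12 min more

* target, in percent of the substrate first charged, at 40 min
* the option that brings most further target ("none" if no option brings more than 2 percentage points) (south-east / north-west / west / south-west / none)
* target present, in percent of the substrate first charged, after north-west
* target present, in percent of the substrate first charged, after west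

- what is added takes up no volume worth counting
- the numbers in the tables scatter with a standard deviation of 0.3 percentage points

- In zeta the target rate is 0.0103 min⁻¹ of the charge between 6.00 min and 12.0 min, but 0.00263 min⁻¹ between 12.0 min and 20.0 min, so it is falling.
- I treat this fall as a first-order decay and read from it the rate halving time, the time in which the target rate drops by a factor of two: 3.54 min, a reading that carries the scatter.
- On a decay of this kind, the gain still to come from any moment is that moment's rate times the halving time over ln(2).
- From the last zeta reading this gives 0.23 points, so I expect 42.3% at 40 min, with 43.7% of the substrate still unused at the last reading.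
- At 40 min the rate stands at 0.911% of its value in the second interval, and the gain to come is 0.012 points.
- To reach the 2 points margin, that gain has to grow by a factor of 164; for comparison, delta, with 2 equiv of partner against 1 equiv in zeta, reads 38.4% at 4.00 min, and zeta reads 33.4% at the later 6.00 min.
- So I commit to none, with the target unchanged after north-west and west. This is a bet that the rate follows a dying radical supply, since a reversible stall could look the same in these readings.
- The forecast differs: it gives 42.4% (41.8% to 43.2%), chooses west, expects 52% after north-west and 53% after west, and reads the plateau as reversible, “not dead initiator”.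
- The flask gives 41.8% and none, west adding 0.014 points; at 40.0 min it holds 0.0086% of its initiator, whose half-life by its own decomposition is 3.0 min.

    partner ⇌ dormant form (K = 2.50, k = 0.00890 s⁻¹)
    substrate + initiating radical → capped initiator + first chain carrier (k = 6.40 × 10⁵ L mol⁻¹ s⁻¹)
    substrate + second chain carrier → by-product + first chain carrier (k = 38000 L mol⁻¹ s⁻¹)
    transfer agent + first chain carrier → side product + idle radical (kL = 5000 L mol⁻¹ s⁻¹)
    2 second chain carrier → ended chains A (k = 1.00 × 10⁹ L mol⁻¹ s⁻¹)
    2 idle radical → ended radicals (k = 6.00 × 10⁷ L mol⁻¹ s⁻¹)
    partner + first chain carrier → target + second chain carrier (k = 88000 L mol⁻¹ s⁻¹)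
    initiator → 2 initiating radical (k = 0.00390 s⁻¹)
    2 first chain carrier → ended chains B (k = 6.00 × 10⁸ L mol⁻¹ s⁻¹)
    2 partner → self-condensation product (k = 0.100 L mol⁻¹ s⁻¹)

- The halving time also carries to delta: its last interval runs at 0.0430 min⁻¹ of the charge, so 3.54 min adds 22 points to its last reading and gives 60.4%, and the delta flask at 40 min stands at 58.6%.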